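**Assumption:** CNP0333046.1 is read as 13-oxo-13,14-secoabiet-7-ene-14,18-dioic acid (abietane numbering C1–C20 is used for all bicyclic compounds); geranyl bromide, trimethyl(prop-1-yn-1-yl)silane and 4-methylpent-1-en-3-one are bought.

## Retrosynthetic overview

1. Target ⇐ Δ7 14,18-diol (oxidation of both primary alcohols) ⇐ 18-hydroxy 8(14)-exo-methylene bicycle (copalyl-type alkene) by epoxidation and epoxide-to-allylic-alcohol isomerisation.
2. Bicycle ⇐ one cation–olefin cascade of an acyclic (R)-2-methyl-2-alkyloxirane / (E)-alkene / (Z)-allylsilane: ring A first (C4–C5, oxirane opened at C4 with inversion, its oxygen left on C18), then ring B (C10–C9, loss of silicon).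
3. Oxirane ⇐ (R)-1,2-diol ⇐ hydride opening of a Sharpless epoxy alcohol ⇐ SeO2 oxidation of the terminal (E)-methyl group.
4. Allylsilane and keto side chain ⇐ syn-carbocupration of a terminal alkyne with Me3SiCH2Cu, then conjugate addition to isopropyl vinyl ketone.
5. C13 chain ⇐ geranyl bromide + lithiated 1-silylpropyne.

## Route

Step 1
Reactants: 1 geranyl bromide, 2 trimethyl(prop-1-yn-1-yl)silane
Product: 5 (5E)-6,10-dimethylundeca-5,9-dien-1-yne, via (3-lithioprop-1-yn-1-yl)trimethylsilane 3 (not isolated), via silyl dienyne 4 (not isolated)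
Conditions: n-BuLi, THF, −78 °C; add 1, −78 °C → rt; then K2CO3 (cat.), MeOH, rt
Reagents that add atoms: none
Why: SN2 alkylation of the propargylic lithium of a 1-silylpropyne by the primary allylic bromide keeps the (E)-alkene of the geranyl unit, and base-catalysed protodesilylation then frees the terminal alkyne.

Step 2
Reactants: 5 (5E)-6,10-dimethylundeca-5,9-dien-1-yne
Product: 6 (2E,6E)-2,6-dimethylundeca-2,6-dien-10-yn-1-ol
Conditions: SeO2 (0.3 equiv), t-BuOOH (3 equiv), salicylic acid (cat.), CH2Cl2, 0 °C → rt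
Reagents that add atoms: selenium dioxide (O=[Se]=O), tert-butyl hydroperoxide (CC(C)(C)OO)
Why: Sharpless–Umbreit allylic oxidation (ene reaction then [2,3]-sigmatropic shift) goes preferentially at the terminal, least hindered trisubstituted alkene and oxidises only its (E)-methyl group, which becomes C18.

Step 3
Reactants: 6 (2E,6E)-2,6-dimethylundeca-2,6-dien-10-yn-1-ol
Product: 7 [(2S,3S)-2-methyl-3-[(3E)-3-methyloct-3-en-7-yn-1-yl]oxiran-2-yl]methanol
Conditions: Ti(OiPr)4 (10 mol %), L-(+)-diethyl tartrate (12 mol %), t-BuOOH, 4 Å MS, CH2Cl2, −20 °C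
Reagents that add atoms: tert-butyl hydroperoxide (CC(C)(C)OO)
Why: Sharpless asymmetric epoxidation is directed by the allylic hydroxyl (the other alkene and the alkyne are untouched), and L-(+)-tartrate gives the (2S,3S)-epoxide, which fixes the future C4 carbinol centre.

Step 4
Reactants: 7 [(2S,3S)-2-methyl-3-[(3E)-3-methyloct-3-en-7-yn-1-yl]oxiran-2-yl]methanol
Product: 8 (2R,6E)-2,6-dimethylundec-6-en-10-yne-1,2-diol
Conditions: LiAlH4, THF, 0 °C → rt
Reagents that add atoms: none
Why: Regioselective reductive epoxide opening, hydride attacking the less substituted oxirane carbon (C3) in SN2 fashion, leaves the C4–O bond intact, so the tertiary alcohol keeps its configuration (R in the diol).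

Step 5
Reactants: 8 (2R,6E)-2,6-dimethylundec-6-en-10-yne-1,2-diol, 9 4-methylpent-1-en-3-one
Product: 12 (2R,6E,10Z)-1,2-dihydroxy-2,6,15-trimethyl-10-[(trimethylsilyl)methyl]hexadeca-6,10-dien-14-one, via alkenylcopper dialkoxide 10 (not isolated), via tris-silyl enol ether 11 (not isolated)
Conditions: Me3SiCH2MgCl (5 equiv), CuBr·SMe2 (3 equiv), Et2O/Me2S/THF, −40 → 0 °C; then Me3SiCl, 9, −78 → −30 °C; K2CO3 (cat.), MeOH work-up
Reagents that add atoms: (trimethylsilyl)methylmagnesium chloride (C[Si](C)(C)C[Mg]Cl)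
Why: Normant carbocupration adds CH2SiMe3 to the internal and copper to the terminal alkyne carbon in a syn fashion (hydroxyls ride as magnesium alkoxides), and Me3SiCl-accelerated conjugate addition of the alkenylcopper to the enone with retention gives the trisubstituted allylsilane with the keto side chain cis to CH2SiMe3.

Step 6
Reactants: 12 (2R,6E,10Z)-1,2-dihydroxy-2,6,15-trimethyl-10-[(trimethylsilyl)methyl]hexadeca-6,10-dien-14-one
Product: 14 (6Z,10E)-2,11-dimethyl-14-[(2R)-2-methyloxiran-2-yl]-7-[(trimethylsilyl)methyl]tetradeca-6,10-dien-3-one, via primary tosylate 13 (not isolated)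
Conditions: TsCl, Et3N, DMAP (cat.), CH2Cl2, 0 °C; then K2CO3, MeOH, rt
Reagents that add atoms: none
Why: Selective sulfonylation of the primary hydroxyl and intramolecular Williamson closure by the tertiary alkoxide form the 2,2-disubstituted oxirane without breaking the C4–O bond, so the oxirane is (R).

Step 7
Reactants: 14 (6Z,10E)-2,11-dimethyl-14-[(2R)-2-methyloxiran-2-yl]-7-[(trimethylsilyl)methyl]tetradeca-6,10-dien-3-one
Product: 15 18-hydroxy-13,14-secoabiet-8(14)-en-13-one
Conditions: MeAlCl2 (2.5 equiv), CH2Cl2, −78 °C; Et3N/MeOH quench at −78 °C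
Reagents that add atoms: none
Why: Lewis-acid-triggered biomimetic cation–olefin bicyclisation through a chair–chair fold (Stork–Eschenmoser), in which C5 opens the oxirane at tertiary C4 with inversion (oxygen stays on C18, the bulky CH2O–Al group equatorial), the (E)-alkene passes the cation to C10 (trans fusion) and the (Z)-allylsilane closes ring B with loss of silicon (Sakurai-type termination, 9α-H), so all four stereocentres follow from the single oxirane centre, and the cold quench avoids a later carbonyl-ene closure onto the ketone.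

Step 8
Reactants: 15 18-hydroxy-13,14-secoabiet-8(14)-en-13-one
Product: 16 8α,14-epoxy-18-hydroxy-13,14-secoabietan-13-one
Conditions: mCPBA (1.1 equiv), CH2Cl2, 0 °C
Reagents that add atoms: 3-chloroperbenzoic acid (OOC(=O)c1cccc(Cl)c1)
Why: Prilezhaev epoxidation of the only alkene occurs from the α-face, opposite the axial C10 methyl group, and is faster than Baeyer–Villiger attack on the hindered ketone.

Step 9
Reactants: 16 8α,14-epoxy-18-hydroxy-13,14-secoabietan-13-one
Product: 17 14,18-dihydroxy-13,14-secoabiet-7-en-13-one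
Conditions: (C5H5)2TiCl2 (2.5 equiv), Mn dust, THF, rt; dilute HCl work-up
Reagents that add atoms: none
Why: Titanocene chloride (trivalent titanium) opens the spiro-oxirane homolytically to the tertiary C8 radical (Nugent–RajanBabu opening), a second equivalent traps it, and β-hydride elimination towards the less hindered C7 methylene gives the Δ7 allylic alcohol without base, so the ketone is not enolised and the C8 centre disappears.

Step 10
Reactants: 17 14,18-dihydroxy-13,14-secoabiet-7-en-13-one
Product: 19 13-oxo-13,14-secoabiet-7-ene-14,18-dioic acid, via dialdehyde 18 (not isolated)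
Conditions: TEMPO (cat.), NaClO2, NaOCl (cat.), MeCN/phosphate buffer pH 6.7, 35 °C
Reagents that add atoms: sodium chlorite ([Na+].[O-]Cl=O)
Why: Nitroxyl-mediated alcohol oxidation followed in the same pot by Lindgren–Pinnick chlorite oxidation converts the allylic and the neopentyl primary alcohol to acids without touching the ketone, the alkene or any stereocentre.

## Compound list

1 | geranyl bromide, (2E)-1-bromo-3,7-dimethylocta-2,6-diene | CC(C)=CCC/C(C)=C/CBr | starting material
2 | trimethyl(prop-1-yn-1-yl)silane | CC#C[Si](C)(C)C | starting material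
3 | (3-lithioprop-1-yn-1-yl)trimethylsilane | [Li]CC#C[Si](C)(C)C | intermediate
4 | [(5E)-6,10-dimethylundeca-5,9-dien-1-yn-1-yl]trimethylsilane | C[Si](C)(C)C#CCC/C=C(\C)CCC=C(C)C | intermediate
5 | (5E)-6,10-dimethylundeca-5,9-dien-1-yne | C#CCC/C=C(\C)CCC=C(C)C | intermediate
6 | (2E,6E)-2,6-dimethylundeca-2,6-dien-10-yn-1-ol | C#CCC/C=C(\C)CC/C=C(\C)CO | intermediate
7 | [(2S,3S)-2-methyl-3-[(3E)-3-methyloct-3-en-7-yn-1-yl]oxiran-2-yl]methanol | C#CCC/C=C(\C)CC[C@@H]1O[C@@]1(C)CO | intermediate
8 | (2R,6E)-2,6-dimethylundec-6-en-10-yne-1,2-diol | C#CCC/C=C(\C)CCC[C@@](C)(O)CO | intermediate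
9 | 4-methylpent-1-en-3-one (isopropyl vinyl ketone) | CC(C)C(=O)C=C | starting material
10 | alkenylcopper from syn-addition of Me3SiCH2Cu to 8 (copper cis to CH2SiMe3, both hydroxyls as OMgCl) | [Cu]\C=C(/C[Si](C)(C)C)CC/C=C(\C)CCC[C@@](C)(O[Mg]Cl)CO[Mg]Cl | intermediate
11 | trimethylsilyl enol ether of 12 with both hydroxyls as trimethylsilyl ethers | C[Si](C)(C)OC(C(C)C)=CC\C=C(/C[Si](C)(C)C)CC/C=C(\C)CCC[C@@](C)(O[Si](C)(C)C)CO[Si](C)(C)C | intermediate
12 | (2R,6E,10Z)-1,2-dihydroxy-2,6,15-trimethyl-10-[(trimethylsilyl)methyl]hexadeca-6,10-dien-14-one | CC(C)C(=O)CC\C=C(/C[Si](C)(C)C)CC/C=C(\C)CCC[C@@](C)(O)CO | intermediate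
13 | (2R,6E,10Z)-2-hydroxy-2,6,15-trimethyl-14-oxo-10-[(trimethylsilyl)methyl]hexadeca-6,10-dien-1-yl 4-methylbenzenesulfonate | CC(C)C(=O)CC\C=C(/C[Si](C)(C)C)CC/C=C(\C)CCC[C@@](C)(O)COS(=O)(=O)c1ccc(C)cc1 | intermediate
14 | (6Z,10E)-2,11-dimethyl-14-[(2R)-2-methyloxiran-2-yl]-7-[(trimethylsilyl)methyl]tetradeca-6,10-dien-3-one | CC(C)C(=O)CC\C=C(/C[Si](C)(C)C)CC/C=C(\C)CCC[C@]1(C)CO1 | intermediate
15 | 18-hydroxy-13,14-secoabiet-8(14)-en-13-one (4R; 5α-H, 9α-H, 10β-CH3, 4α-CH2OH) | CC(C)C(=O)CC[C@H]1C(=C)CC[C@@H]2[C@]1(C)CCC[C@@]2(C)CO | intermediate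
16 | 8α,14-epoxy-18-hydroxy-13,14-secoabietan-13-one | CC(C)C(=O)CC[C@H]1[C@@]3(CO3)CC[C@@H]2[C@]1(C)CCC[C@@]2(C)CO | intermediate
17 | 14,18-dihydroxy-13,14-secoabiet-7-en-13-one | CC(C)C(=O)CC[C@H]1C(CO)=CC[C@@H]2[C@]1(C)CCC[C@@]2(C)CO | intermediate
18 | 13-oxo-13,14-secoabiet-7-ene-14,18-dial | CC(C)C(=O)CC[C@H]1C(C=O)=CC[C@@H]2[C@]1(C)CCC[C@@]2(C)C=O | intermediate
19 | 13-oxo-13,14-secoabiet-7-ene-14,18-dioic acid (CNP0333046.1) | CC(C)C(=O)CC[C@H]1C(C(=O)O)=CC[C@@H]2[C@]1(C)CCC[C@@]2(C)C(=O)O | target

## Step count and risks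

Total steps: 10. Longest linear sequence: 10 steps (1 → 19).

**Step 5 (carbocupration and conjugate addition on the free diol).** The magnesium dialkoxide may be poorly soluble in ether, and Me3SiCH2Cu is a sluggish carbocuprating reagent. The fallback sets out from 8 and comes back at 12. It is a nickel-catalysed three-component alkylative coupling of 8, 9 and (Me3SiCH2)2Zn (3 equiv) with Ni(C8H12)2 (zerovalent nickel, 10 mol %) in THF at 0 °C. Oxidative cyclisation joins the enone β-carbon to the terminal alkyne carbon, and transmetalation with reductive elimination places CH2SiMe3 on the internal carbon syn to it. Aqueous work-up gives 12 directly; this fallback makes no new compound, F0.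

**Step 7 (oxirane-initiated bicyclisation).** The 2,2-disubstituted oxirane can undergo Meinwald rearrangement to the aldehyde, the cascade can stop after ring A, or the C18 group can end up axial. The fallback sets out from 12 and comes back at 15, and changes the initiating electrophile to a cyclic sulfate, which ionises at C4 with the same single inversion but cannot undergo a hydride shift to an aldehyde. Diol 12 with 1,1′-sulfonyldiimidazole and DBU in THF gives the 4,18-cyclic sulfate (4R)-1,3,2-dioxathiolane 2,2-dioxide F1. BF3·OEt2 in CH2Cl2 at −78 °C then triggers the same chair–chair cyclisation with loss of silicon to 13-oxo-13,14-secoabiet-8(14)-en-18-yl hydrogen sulfate F2. Hydrolysis of F2 with catalytic H2SO4 in moist THF gives 15.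

**Step 9 (regiochemistry of the epoxide-to-allylic-alcohol isomerisation).** β-Hydride loss could go towards C9, or the C8 radical could be reduced. The fallback sets out from 15 and comes back at 17, bypassing 16. It is a Schenck ene reaction of 15 with singlet oxygen (O2, tetraphenylporphyrin, visible light, CH2Cl2, 0 °C). Oxygen adds to C14 with shift of the alkene to C7–C8, giving 14-hydroperoxy-18-hydroxy-13,14-secoabiet-7-en-13-one F3. Reduction of F3 in the same flask with PPh3 gives 17.

## Further compounds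

F0 | step 5 | none | none
F1 | step 7 | (4R)-4-methyl-4-[(4E,8Z)-4,13-dimethyl-12-oxo-8-[(trimethylsilyl)methyl]tetradeca-4,8-dien-1-yl]-1,3,2-dioxathiolane 2,2-dioxide | CC(C)C(=O)CC\C=C(/C[Si](C)(C)C)CC/C=C(\C)CCC[C@]1(C)COS(=O)(=O)O1
F2 | step 7 | 13-oxo-13,14-secoabiet-8(14)-en-18-yl hydrogen sulfate | CC(C)C(=O)CC[C@H]1C(=C)CC[C@@H]2[C@]1(C)CCC[C@@]2(C)COS(=O)(=O)O
F3 | step 9 | 14-hydroperoxy-18-hydroxy-13,14-secoabiet-7-en-13-one | CC(C)C(=O)CC[C@H]1C(COO)=CC[C@@H]2[C@]1(C)CCC[C@@]2(C)CO
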